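**Retrosynthetic overview**

1. Numbering as in quinic acid (C1 carbinol/carboxyl carbon, C2 and C6 methylenes, C3 and C4 ester carbons, C5 free carbinol). Burkinabin A 13 ⇐ one global hydrogenolysis of 12 ⇐ bis-aroylation of the cis-3,4-diol 9 ⇐ OsO4 dihydroxylation of cyclohexene 8 anti to its C5 benzyloxy group.
2. 8 ⇐ enantioconvergent palladium-catalysed allylic etherification of racemic carbonate 7; its π-allyl complex over C3–C4–C5 has a mirror plane through C1 and C4, so the chiral ligand alone fixes the absolute configuration ⇐ hydroxyl-directed reduction of racemic enone 5.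
3. Key disconnection: ring bonds C1–C6 and C2–C3 are formed together. A Lewis acid cleaves a C–C bond of the symmetric 3-(benzyloxy)cyclobutanone 3, and the four-carbon unit C3–C4–C5(=O)–C6 joins the pyruvate silyl enol ether 2 (C1, C2 and the carboxyl) in a formal [4+2] cycloaddition.
4. Enabling feature: in the cyclohexane the C5 oxygen is 1,3 to the tertiary carbinol C1 and C3 is β to C5. With C5 at the ketone level, C3–C4–C5–C6 is a ring-opened 3-alkoxycyclobutanone (oxocarbenium at C3, enolate at C6) and C1–C2 is an enolised α-keto ester, so both new bonds are polarity-matched; the C3=C4 alkene left after loss of the alkoxy group later takes the two ester oxygens.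
5. Ring order: the cyclohexane is the only ring built (step 2); the four-membered ring is consumed in the same step.

Key step: step 2

Remark: compounds 4 to 7 are racemic; where relative configuration matters, the SMILES shows the enantiomer that maps onto the target and the name carries the prefix rac.
Remark: the (S,S)-ligand in step 5 is assigned by analogy with enantioconvergent substitutions of 2-cyclohexenyl carbonates; the sense must be confirmed on the first run, and the (R,R)-ligand gives the mirror-image ether by the same procedure.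

**Route**

Step 1
Reactants: 1 benzyl pyruvate (benzyl 2-oxopropanoate)
Product: 2 benzyl 2-[(trimethylsilyl)oxy]prop-2-enoate
Conditions: TMSCl, Et3N, Et2O, 0 °C → rt; filtration, distillation
Reagents that add atoms: chlorotrimethylsilane, C[Si](C)(C)Cl
Why: Soft enolisation of the α-keto ester by the amine and O-silylation give the silyl enol ether (standard silyl enol ether formation; the methyl group is the only enolisable position).

Step 2
Reactants: 2 benzyl 2-[(trimethylsilyl)oxy]prop-2-enoate; 3 3-(benzyloxy)cyclobutan-1-one
Product: 5 benzyl rac-1-hydroxy-5-oxocyclohex-3-ene-1-carboxylate, via silyl ether cycloadduct 4 (not isolated)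
Conditions: EtAlCl2 (1.1 equiv), CH2Cl2, −78 → −40 °C; 1 M HCl quench; crude 4 then TsOH·H2O (0.2 equiv), CH2Cl2, 40 °C
Reagents that add atoms: none
Why: EtAlCl2 binds the carbonyl of 3 and the strained bond between the benzyloxy-bearing carbon and an α-carbon (C3–C6) breaks heterolytically to a 1,4-zwitterion, a benzyloxy-stabilised oxocarbenium ion at C3 and an aluminium enolate at C5–C6; because 3 is symmetric only one zwitterion can form. The CH2 terminus of 2 (C2) adds to the oxocarbenium carbon (bond C2–C3), and the silyloxy-stabilised cation at C1 that results is trapped by the enolate carbon C6 in a 6-(enolexo)-exo-trig aldol closure (bond C1–C6) to give 4. The closest known reaction type is the Lewis-acid formal [4+2] cycloaddition of 3-alkoxycyclobutanones with silyl enol ethers, a Mukaiyama-type addition followed by intramolecular aldol addition. The carbocycle is the only ring formed and closes in the aldol step; the quaternary centre C1 is formed without control and is racemic by design, because its absolute configuration is imposed in step 5, and the transient centre C3 is erased. TsOH then removes the trimethylsilyl group and eliminates benzyl alcohol from the β-benzyloxy ketone through the enol to give the conjugated C3=C4 enone. The selectivity needed is loss of the C3 benzyloxy group and not of the C1 hydroxyl; departure from C1 would build positive charge next to the ester carbonyl and is disfavoured, and mild acid at 40 °C is chosen to avoid dehydration and aromatisation.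

Step 3
Reactants: 5 benzyl rac-1-hydroxy-5-oxocyclohex-3-ene-1-carboxylate
Product: 6 benzyl rac-(1S,5R)-1,5-dihydroxycyclohex-3-ene-1-carboxylate
Conditions: Me4NBH(OAc)3 (3 equiv), MeCN/AcOH 1:1, −30 °C
Reagents that add atoms: none
Why: Evans–Saksena hydroxyl-directed reduction: the tertiary C1 hydroxyl exchanges onto boron and delivers hydride to the C5 carbonyl on its own face, so the new C5 hydroxyl ends anti to the C1 hydroxyl and cis to the ester, and the acidic medium suppresses β-elimination of the C1 hydroxyl.

Step 4
Reactants: 6 benzyl rac-(1S,5R)-1,5-dihydroxycyclohex-3-ene-1-carboxylate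
Product: 7 benzyl rac-(1S,5R)-5-{[(benzyloxy)carbonyl]oxy}-1-hydroxycyclohex-3-ene-1-carboxylate
Conditions: CbzCl (1.2 equiv), pyridine, DMAP (cat.), CH2Cl2, 0 °C
Reagents that add atoms: benzyl chloroformate, O=C(Cl)OCc1ccccc1
Why: Chemoselective carbonate formation at the secondary allylic hydroxyl; the tertiary α-hydroxy ester is too hindered to react with a chloroformate in pyridine.

Step 5
Reactants: 7 benzyl rac-(1S,5R)-5-{[(benzyloxy)carbonyl]oxy}-1-hydroxycyclohex-3-ene-1-carboxylate
Product: 8 benzyl (1S,5R)-5-(benzyloxy)-1-hydroxycyclohex-3-ene-1-carboxylate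
Conditions: [Pd(C3H5)Cl]2 (2.5 mol %), (S,S)-DACH-phenyl ligand N,N'-[(1S,2S)-cyclohexane-1,2-diyl]bis[2-(diphenylphosphanyl)benzamide] (7.5 mol %), BnOH (1.2 equiv), ZnEt2 (0.6 equiv), THF, 0 °C → rt; aq. NH4Cl work-up
Reagents that add atoms: benzyl alcohol, OCc1ccccc1
Why: Tsuji–Trost allylic etherification with a zinc alkoxide, run as an enantioconvergent substitution of a racemic 2-cycloalkenyl carbonate: zerovalent palladium ionises both enantiomers of 7 anti to the carbonate to the same π-allyl complex over C3–C4–C5 (mirror plane through C1 and C4), the chiral ligand selects the allyl terminus, and outer-sphere attack anti to palladium returns the oxygen to the face of the ester, which sets C5 and thereby C1.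

Step 6
Reactants: 8 benzyl (1S,5R)-5-(benzyloxy)-1-hydroxycyclohex-3-ene-1-carboxylate
Product: 9 benzyl (1S,3R,4R,5R)-5-(benzyloxy)-1,3,4-trihydroxycyclohexane-1-carboxylate
Conditions: OsO4 (2 mol %), NMO (1.5 equiv), acetone/H2O 8:1, rt
Reagents that add atoms: N-methylmorpholine N-oxide, C[N+]1([O-])CCOCC1; water, O
Why: Catalytic OsO4/NMO syn-dihydroxylation adds to the C3=C4 face anti to the allylic C5 benzyloxy group and to the ester on the same face, so both new hydroxyls end cis to the C1 hydroxyl and trans to the C5 oxygen (the quinic acid pattern).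

Step 7
Reactants: 10 4-(benzyloxy)-3-methoxybenzoic acid
Product: 11 4-(benzyloxy)-3-methoxybenzoyl chloride
Conditions: (COCl)2, DMF (cat.), CH2Cl2, 0 °C → rt
Reagents that add atoms: oxalyl chloride, O=C(Cl)C(=O)Cl
Why: Standard acid chloride formation through the Vilsmeier-type chloroiminium species; the aryl benzyl ether and methoxy group are inert.

Step 8
Reactants: 9 benzyl (1S,3R,4R,5R)-5-(benzyloxy)-1,3,4-trihydroxycyclohexane-1-carboxylate; 11 4-(benzyloxy)-3-methoxybenzoyl chloride (2.4 equiv)
Product: 12 benzyl (1R,3R,4S,5R)-5-(benzyloxy)-3,4-bis{[4-(benzyloxy)-3-methoxybenzoyl]oxy}-1-hydroxycyclohexane-1-carboxylate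
Conditions: pyridine, DMAP (0.2 equiv), CH2Cl2, 0 °C → rt
Reagents that add atoms: none
Why: DMAP-catalysed acylation of the two secondary hydroxyls of the cis-3,4-diol; the hindered tertiary C1 hydroxyl stays free and the C5 oxygen is blocked as its benzyl ether, so the ester pattern of the target is fixed here.

Step 9
Reactants: 12 benzyl (1R,3R,4S,5R)-5-(benzyloxy)-3,4-bis{[4-(benzyloxy)-3-methoxybenzoyl]oxy}-1-hydroxycyclohexane-1-carboxylate
Product: 13 Burkinabin A, (1R,3R,4S,5R)-1,5-dihydroxy-3,4-bis[(4-hydroxy-3-methoxybenzoyl)oxy]cyclohexane-1-carboxylic acid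
Conditions: H2 (1 atm), Pd/C (10 %), THF/MeOH, rt
Reagents that add atoms: none
Why: Heterogeneous hydrogenolysis removes all four O-benzyl groups (benzyl ester, secondary benzyl ether, two aryl benzyl ethers) under neutral conditions, which avoids acyl migration and leaves the aroyl esters and all stereocentres untouched.

**Compound list**

1 | benzyl pyruvate (benzyl 2-oxopropanoate) | CC(=O)C(=O)OCc1ccccc1 | starting material
2 | benzyl 2-[(trimethylsilyl)oxy]prop-2-enoate | C=C(O[Si](C)(C)C)C(=O)OCc1ccccc1 | intermediate
3 | 3-(benzyloxy)cyclobutan-1-one | O=C1CC(OCc2ccccc2)C1 | starting material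
4 | benzyl rac-3-(benzyloxy)-5-oxo-1-[(trimethylsilyl)oxy]cyclohexane-1-carboxylate (silyl ether cycloadduct, diastereomer mixture) | O=C1CC(OCc2ccccc2)CC(O[Si](C)(C)C)(C(=O)OCc2ccccc2)C1 | intermediate (not isolated)
5 | benzyl rac-1-hydroxy-5-oxocyclohex-3-ene-1-carboxylate | O=C1C=CCC(O)(C(=O)OCc2ccccc2)C1 | intermediate
6 | benzyl rac-(1S,5R)-1,5-dihydroxycyclohex-3-ene-1-carboxylate | C1=C[C@H](O)C[C@](O)(C(=O)OCc2ccccc2)C1 | intermediate
7 | benzyl rac-(1S,5R)-5-{[(benzyloxy)carbonyl]oxy}-1-hydroxycyclohex-3-ene-1-carboxylate | C1=C[C@H](OC(=O)OCc2ccccc2)C[C@](O)(C(=O)OCc2ccccc2)C1 | intermediate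
8 | benzyl (1S,5R)-5-(benzyloxy)-1-hydroxycyclohex-3-ene-1-carboxylate | C1=C[C@H](OCc2ccccc2)C[C@](O)(C(=O)OCc2ccccc2)C1 | intermediate
9 | benzyl (1S,3R,4R,5R)-5-(benzyloxy)-1,3,4-trihydroxycyclohexane-1-carboxylate | O[C@H]1[C@H](OCc2ccccc2)C[C@](O)(C(=O)OCc2ccccc2)C[C@H]1O | intermediate
10 | 4-(benzyloxy)-3-methoxybenzoic acid | COc1cc(C(=O)O)ccc1OCc1ccccc1 | starting material
11 | 4-(benzyloxy)-3-methoxybenzoyl chloride | COc1cc(C(=O)Cl)ccc1OCc1ccccc1 | intermediate
12 | benzyl (1R,3R,4S,5R)-5-(benzyloxy)-3,4-bis{[4-(benzyloxy)-3-methoxybenzoyl]oxy}-1-hydroxycyclohexane-1-carboxylate | COc1cc(C(=O)O[C@H]2[C@H](OCc3ccccc3)C[C@](O)(C(=O)OCc3ccccc3)C[C@H]2OC(=O)c2ccc(OCc3ccccc3)c(OC)c2)ccc1OCc1ccccc1 | intermediate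
13 | Burkinabin A, (1R,3R,4S,5R)-1,5-dihydroxy-3,4-bis[(4-hydroxy-3-methoxybenzoyl)oxy]cyclohexane-1-carboxylic acid | COc1cc(C(=O)O[C@H]2[C@H](O)C[C@](O)(C(=O)O)C[C@H]2OC(=O)c2ccc(O)c(OC)c2)ccc1O | target

**Step count and risks**

Total step count: 9. Longest linear sequence: 8 steps (steps 1 to 6, 8 and 9, from benzyl pyruvate); step 7 is a one-step side branch.

Steps most likely to fail:

Step 2. The ring-opened zwitterion may self-condense faster than the weakly nucleophilic 2-silyloxyacrylate captures it, or the acid treatment may dehydrate the β-hydroxy enone further and aromatise it. The fallback is the classical Diels–Alder construction of the same two ring bonds; it sets out from 1 and comes back at 6. Compound 1 is heated with Ac2O and catalytic TsOH to give the enol acetate benzyl 2-acetoxyprop-2-enoate F1. Thermal Diels–Alder reaction of F1 with buta-1,3-diene (toluene, 140 °C, sealed tube, hydroquinone) gives benzyl rac-1-acetoxycyclohex-3-ene-1-carboxylate F2. LiOH in THF/water cleaves both esters to rac-1-hydroxycyclohex-3-ene-1-carboxylic acid F3. Iodolactonisation (I2, NaHCO3, CH2Cl2/water) gives the bridged iodolactone rac-1-hydroxy-4-iodo-6-oxabicyclo[3.2.1]octan-7-one F4, with iodine trans to the lactone oxygen. DBU in toluene at 80 °C eliminates hydrogen iodide to the allylic lactone rac-1-hydroxy-6-oxabicyclo[3.2.1]oct-3-en-7-one F5. Benzyl alcohol with catalytic sodium benzyloxide opens the strained lactone to 6, whose C5 hydroxyl is cis to the ester by construction.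

Step 5. Attack of the hard zinc alkoxide on the π-allyl complex may be slow, so that β-hydride elimination to the cyclohexadiene or poor enantioselection takes over. The fallback is an enzymatic kinetic resolution followed by acid-catalysed benzylation; it sets out from 6 and comes back at 8, and steps 4 and 5 are then not needed. Immobilised Candida antarctica lipase B and vinyl acetate in MTBE acetylate the secondary hydroxyl of one enantiomer only. The empirical size rule for lipases, with the C6 arm that carries the quaternary carbon as the large group, predicts that the (5S)-alcohol reacts and gives benzyl (1R,5S)-5-acetoxy-1-hydroxycyclohex-3-ene-1-carboxylate F6, which is separated. The unreacted (1S,5R)-enantiomer of 6 is benzylated at the secondary hydroxyl with benzyl 2,2,2-trichloroacetimidate and catalytic TfOH to give 8.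

Step 3. Facial selectivity may be poor if hydride is not delivered through the boron-bound C1 hydroxyl, or conjugate reduction may compete. The fallback is an undirected 1,2-reduction with lactonisation as a stereochemical filter; it sets out from 5 and comes back at 6. Luche reduction (NaBH4, CeCl3·7H2O, MeOH, −78 °C) gives 6 together with its C5 epimer benzyl rac-(1S,5S)-1,5-dihydroxycyclohex-3-ene-1-carboxylate F7. Catalytic TsOH in toluene at 80 °C lactonises only the 1,5-cis hydroxy ester 6 to the allylic lactone rac-1-hydroxy-6-oxabicyclo[3.2.1]oct-3-en-7-one F5 (the same compound as in the fallback for step 2). F7 is separated and returned to 5 with MnO2, and F5 is reopened to 6 with benzyl alcohol and catalytic sodium benzyloxide.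

Further compounds
F1 | step 2 | benzyl 2-acetoxyprop-2-enoate | C=C(OC(C)=O)C(=O)OCc1ccccc1
F2 | step 2 | benzyl rac-1-acetoxycyclohex-3-ene-1-carboxylate | CC(=O)OC1(C(=O)OCc2ccccc2)CC=CCC1
F3 | step 2 | rac-1-hydroxycyclohex-3-ene-1-carboxylic acid | OC1(C(=O)O)CC=CCC1
F4 | step 2 | rac-1-hydroxy-4-iodo-6-oxabicyclo[3.2.1]octan-7-one (iodine trans to the lactone oxygen) | I[C@H]1[C@H]2C[C@](O)(C(=O)O2)CC1
F5 | step 2 | rac-1-hydroxy-6-oxabicyclo[3.2.1]oct-3-en-7-one | C1=C[C@H]2C[C@](O)(C(=O)O2)C1
F6 | step 5 | benzyl (1R,5S)-5-acetoxy-1-hydroxycyclohex-3-ene-1-carboxylate | C1=C[C@@H](OC(C)=O)C[C@@](O)(C(=O)OCc2ccccc2)C1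
F7 | step 3 | benzyl rac-(1S,5S)-1,5-dihydroxycyclohex-3-ene-1-carboxylate | C1=C[C@@H](O)C[C@](O)(C(=O)OCc2ccccc2)C1
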